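**Plan**

- Retrosynthesis: the nine O-benzyl groups are cut first. Ring C of the upper (mesquitol) unit (O1, C2, C3, C4, C4a, C8a) is then taken back to a furan by cutting O1–C2 and joining O1–C3, the 3-oxygen going to C2. The enabling feature is that O1 and the 3-oxygen sit on neighbouring carbons and C2 is benzylic to ring B with the 4'-oxygen para, so a cation at C2 is bridged by O1 and the two oxygens can change places.
- The furan is cut at C3–C4 and O1–C3: a [4+1] annulation of the ring-A ortho-quinone methide (C8a=O, C4a=C4) with an aroyl sulfur ylide that brings C3, C2 (as ketone) and ring B. Last cut: C4–C8 of the lower unit (aryllithium plus salicylaldehyde).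
- Forward: both catechin rings are carried intact; the interflavan C4–C8 bond is made first, then the five-membered furan ring, then ring C by enlargement from five to six atoms, then hydrogenolysis.
- Stereochemistry: the lower unit comes from (+)-catechin. C4 comes from the chiral phosphoric acid in the [4+1] (C3/C4 trans from ring closure and equilibration). The carbinol comes from chelation-controlled reduction. C2 and C3 are set by double inversion in the enlargement, giving the 2,3-trans-3,4-trans flavan.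

Key step: step 9

Remark: the sense of induction of the phosphoric acid in step 7 cannot be predicted with certainty for this substrate; the two trans adducts are diastereomers (the lower unit is enantiopure) and separable, and whichever enantiomer of the acid delivers (2R,3S)-14 as the major one is used.

**Route**

Step 1
Reactants: 1 (+)-catechin
Product: 2 5,7,3',4'-tetra-O-benzyl-(+)-catechin
Conditions: BnBr (4.4 equiv), K2CO3, DMF, 0 °C → rt
Reagents that add atoms: benzyl bromide BrCc1ccccc1
Why: Williamson etherification in which carbonate deprotonates only the four phenols, so the secondary 3-OH stays free and no stereocentre is touched.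

Step 2
Reactants: 2 5,7,3',4'-tetra-O-benzyl-(+)-catechin
Product: 3 3,5,7,3',4'-penta-O-benzyl-(+)-catechin
Conditions: NaH, BnBr, n-Bu4NI (cat.), THF/DMF, 0 °C → rt
Reagents that add atoms: benzyl bromide BrCc1ccccc1
Why: Williamson etherification of the C3 alkoxide, which only engages the O–H bond and therefore keeps both stereocentres.

Step 3
Reactants: 3 3,5,7,3',4'-penta-O-benzyl-(+)-catechin
Product: 4 8-bromo-3,5,7,3',4'-penta-O-benzyl-(+)-catechin
Conditions: NBS (1.0 equiv), CH2Cl2, −20 °C → rt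
Reagents that add atoms: N-bromosuccinimide O=C1CCC(=O)N1Br
Why: electrophilic aromatic bromination of the phloroglucinol-type ring A, for which C8 (between O1 and the 7-benzyloxy group) is the established site in fully benzylated catechins and ring B is much less activated.

Step 4
Reactants: 5 2,3,4-trihydroxybenzaldehyde
Product: 6 3,4-bis(benzyloxy)-2-hydroxybenzaldehyde
Conditions: BnBr (2.05 equiv), K2CO3 (2.1 equiv), DMF, rt
Reagents that add atoms: benzyl bromide BrCc1ccccc1
Why: Williamson etherification under stoichiometric control, in which the 2-OH is tied up in a hydrogen bond to the formyl group and is the last hydroxyl to react.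

Step 5
Reactants: 4 8-bromo-3,5,7,3',4'-penta-O-benzyl-(+)-catechin; 6 3,4-bis(benzyloxy)-2-hydroxybenzaldehyde
Product: 9 [3,4-bis(benzyloxy)-2-hydroxyphenyl](penta-O-benzylcatechin-8-yl)methanol (both carbinol epimers), via 8-lithio-penta-O-benzylcatechin 7 (not isolated), via sodium 2,3-bis(benzyloxy)-6-formylphenoxide 8 (not isolated)
Conditions: 4, t-BuLi (2.0 equiv), THF, −78 °C; then 8 (from 6, NaH 1.0 equiv, THF, 0 °C), −78 → −20 °C; aq NH4Cl
Reagents that add atoms: none
Why: bromine–lithium exchange followed by 1,2-addition of the aryllithium to the aldehyde (the preformed phenoxide saves one equivalent of 7) should forge the C4–C8 bond; the carbinol centre forms unselectively but becomes the sp2 methide carbon in step 7.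

Step 6
Reactants: 10 methyl 3,4-bis(benzyloxy)benzoate
Product: 11 dimethylsulfoxonium 2-[3,4-bis(benzyloxy)phenyl]-2-oxoethylide
Conditions: Me3S(O)I (3 equiv), KOtBu (3 equiv), THF, reflux; then 10, reflux
Reagents that add atoms: trimethylsulfoxonium iodide C[S+](C)(C)=O.[I-]
Why: acylation of dimethylsulfoxonium methylide (Corey–Chaykovsky reagent) by the ester and deprotonation of the acylsulfoxonium salt should give the isolable carbonyl-stabilised ylide; no stereocentre is formed.

Step 7
Reactants: 9 [3,4-bis(benzyloxy)-2-hydroxyphenyl](penta-O-benzylcatechin-8-yl)methanol; 11 dimethylsulfoxonium 2-[3,4-bis(benzyloxy)phenyl]-2-oxoethylide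
Product: 14 (2R,3S)-trans-2-[3,4-bis(benzyloxy)benzoyl]-6,7-bis(benzyloxy)-3-(penta-O-benzylcatechin-8-yl)-2,3-dihydrobenzofuran, via ortho-quinone methide 12 (not isolated), via sulfoxonium betaine 13 (not isolated)
Conditions: 3,3'-bis(2,4,6-triisopropylphenyl)-1,1'-binaphthyl-2,2'-diyl hydrogen phosphate (10 mol %, enantiomer chosen for the 2R,3S adduct), 11 (1.3 equiv), 4 Å MS, CH2Cl2, 0 °C → rt; then Et3N (0.2 equiv), rt
Reagents that add atoms: none
Why: formal [4+1] annulation of an ortho-quinone methide with a carbonyl-stabilised sulfur ylide (acid-induced dehydration of 9 to 12, 1,4-addition of the ylide carbon to C4, then 5-exo-tet displacement of dimethyl sulfoxide by the phenol oxygen), in which the chiral phosphate bound to the quinone methide sets the C4 configuration and the ketone α-centre equilibrates to the trans isomer.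

Step 8
Reactants: 14 (2R,3S)-trans-2-[3,4-bis(benzyloxy)benzoyl]-6,7-bis(benzyloxy)-3-(penta-O-benzylcatechin-8-yl)-2,3-dihydrobenzofuran
Product: 15 (S)-[3,4-bis(benzyloxy)phenyl][(2R,3S)-6,7-bis(benzyloxy)-3-(penta-O-benzylcatechin-8-yl)-2,3-dihydrobenzofuran-2-yl]methanol
Conditions: Zn(BH4)2, Et2O/CH2Cl2, −40 → −20 °C; aq NH4Cl
Reagents that add atoms: none
Why: chelation-controlled (Cram chelate) hydride reduction in which zinc bridges the ketone oxygen and O1 and hydride enters from the face of H-2, away from C3 and its aryl group, which should give the anti (αS) carbinol.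

Step 9
Reactants: 15 (S)-[3,4-bis(benzyloxy)phenyl][(2R,3S)-6,7-bis(benzyloxy)-3-(penta-O-benzylcatechin-8-yl)-2,3-dihydrobenzofuran-2-yl]methanol
Product: 19 nona-O-benzyl mesquitol-(4α→8)-catechin (2R,3S,4S upper unit; free 3-OH), via benzylic trifluoroacetate 16 (not isolated), via bridged aryloxonium trifluoroacetate 17 (not isolated), via flavan 3-O-trifluoroacetate 18 (not isolated)
Conditions: (CF3CO)2O (1.3 equiv), 2,6-di-tert-butyl-4-methylpyridine (2 equiv), CH2Cl2 (0.01 M), −40 °C; then (CF3)2CHOH (20 vol %), −40 → 0 °C; then K2CO3, MeOH, 0 °C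
Reagents that add atoms: trifluoroacetic anhydride O=C(OC(=O)C(F)(F)F)C(F)(F)F
Why: Proposed new method: O-trifluoroacetylation turns the carbinol oxygen into a leaving group on a carbon that ring B (4-benzyloxy para) makes cation-stabilising, and the furan oxygen O1, antiperiplanar to it, displaces it from the rear to give the bridged aryloxonium ion pair 17, whose trifluoroacetate then opens the three-membered ring at C3 from the face opposite O1, so that O1 and the acyloxy group change places across C2–C3 (a dyotropic-type 1,2-exchange) and methanolysis frees the 3-OH. The closest known reaction types are the enlargement of 2-(α-hydroxybenzyl)pyrrolidines to 2-phenylpiperidin-3-ols through aziridinium trifluoroacetates, the Zn(OAc)2-mediated enlargement of tetrahydrofuran-2-yl carbinol sulfonates to tetrahydropyran-3-yl acetates and, in the reverse sense, the solvolytic contraction of flavan-3-yl sulfonates to 2-(α-acyloxybenzyl)dihydrobenzofurans through the same oxonium ion; new here is an aryl-ether oxygen with a benzylic trifluoroacetate driving the enlargement towards the flavan. Ring C is not closed by a fresh cyclisation but grows from the furan by insertion of C2 between O1 and C3 (3-exo-tet closure of O1 onto C2, then SN2 opening at C3, which trades the furan O1–C3 bond for the pyran O1–C2 bond). C2 is set by inversion at the carbinol carbon (αS gives 2R) and C3 by inversion at the furan carbon (2R in 15 gives 3S) while C4 is untouched, so the trans-furan with the anti carbinol maps onto the all-equatorial 2,3-trans-3,4-trans flavan, which is also the expected thermodynamic diastereomer should C2 ionise reversibly. The step needs the acyloxy group to return at C3 and not at C2, and it needs capture by O1 to outrun loss of H-3 (aromatisation to a 2-benzylbenzofuran) and Friedel–Crafts capture of the cation: return at benzylic C2 only regenerates the ionisable ester 16, whereas the secondary non-benzylic ester 18 cannot re-ionise under these conditions and the strained furan is relieved, so material should funnel into 18, while the hindered non-nucleophilic base, low temperature, high dilution and the tight ion pair hold back elimination and intermolecular alkylation.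

Step 10
Reactants: 19 nona-O-benzyl mesquitol-(4α→8)-catechin
Product: 20 mesquitol-(4α→8)-catechin (CNP0231186.1)
Conditions: H2 (1 atm), Pd(OH)2/C, THF/MeOH/H2O, rt; filtration and lyophilisation under argon
Reagents that add atoms: none
Why: hydrogenolysis of the nine benzyl ethers under the conditions used for benzylated proanthocyanidins, which leave the ring C2–O1 bonds, the C4–C8 bond and all five stereocentres untouched.

**Compound list**

1 | (+)-catechin, (2R,3S)-2-(3,4-dihydroxyphenyl)chromane-3,5,7-triol | c1c(O)cc(O)c2C[C@H](O)[C@@H](c3ccc(O)c(O)c3)Oc12 | starting material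
2 | 5,7,3',4'-tetra-O-benzyl-(+)-catechin | c1c(OCc2ccccc2)cc(OCc2ccccc2)c2C[C@H](O)[C@@H](c3ccc(OCc4ccccc4)c(OCc4ccccc4)c3)Oc12 | intermediate
3 | 3,5,7,3',4'-penta-O-benzyl-(+)-catechin | c1c(OCc2ccccc2)cc(OCc2ccccc2)c2C[C@H](OCc3ccccc3)[C@@H](c3ccc(OCc4ccccc4)c(OCc4ccccc4)c3)Oc12 | intermediate
4 | 8-bromo-3,5,7,3',4'-penta-O-benzyl-(+)-catechin | Brc1c(OCc2ccccc2)cc(OCc2ccccc2)c2C[C@H](OCc3ccccc3)[C@@H](c3ccc(OCc4ccccc4)c(OCc4ccccc4)c3)Oc12 | intermediate
5 | 2,3,4-trihydroxybenzaldehyde | O=Cc1ccc(O)c(O)c1O | starting material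
6 | 3,4-bis(benzyloxy)-2-hydroxybenzaldehyde | O=Cc1ccc(OCc2ccccc2)c(OCc2ccccc2)c1O | intermediate
7 | 8-lithio-3,5,7,3',4'-penta-O-benzylcatechin (not isolated) | [Li]c1c(OCc2ccccc2)cc(OCc2ccccc2)c2C[C@H](OCc3ccccc3)[C@@H](c3ccc(OCc4ccccc4)c(OCc4ccccc4)c3)Oc12 | intermediate
8 | sodium 2,3-bis(benzyloxy)-6-formylphenoxide (not isolated) | [Na+].[O-]c1c(C=O)ccc(OCc2ccccc2)c1OCc1ccccc1 | intermediate
9 | [3,4-bis(benzyloxy)-2-hydroxyphenyl](3,5,7,3',4'-penta-O-benzylcatechin-8-yl)methanol, both carbinol epimers | OC(c5ccc(OCc6ccccc6)c(OCc6ccccc6)c5O)c1c(OCc2ccccc2)cc(OCc2ccccc2)c2C[C@H](OCc3ccccc3)[C@@H](c3ccc(OCc4ccccc4)c(OCc4ccccc4)c3)Oc12 | intermediate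
10 | methyl 3,4-bis(benzyloxy)benzoate | COC(=O)c1ccc(OCc2ccccc2)c(OCc2ccccc2)c1 | starting material
11 | dimethylsulfoxonium 2-[3,4-bis(benzyloxy)phenyl]-2-oxoethylide | CS(C)(=O)=CC(=O)c1ccc(OCc2ccccc2)c(OCc2ccccc2)c1 | intermediate
12 | ortho-quinone methide, 2,3-bis(benzyloxy)-6-[(penta-O-benzylcatechin-8-yl)methylidene]cyclohexa-2,4-dien-1-one (not isolated) | O=C5C(OCc6ccccc6)=C(OCc6ccccc6)C=CC5=Cc1c(OCc2ccccc2)cc(OCc2ccccc2)c2C[C@H](OCc3ccccc3)[C@@H](c3ccc(OCc4ccccc4)c(OCc4ccccc4)c3)Oc12 | intermediate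
13 | sulfoxonium betaine from addition of 11 to C4 of 12, 4S (not isolated) | [O-]c5c(OCc6ccccc6)c(OCc6ccccc6)ccc5[C@@H](c1c(OCc2ccccc2)cc(OCc2ccccc2)c2C[C@H](OCc3ccccc3)[C@@H](c3ccc(OCc4ccccc4)c(OCc4ccccc4)c3)Oc12)C(C(=O)c1ccc(OCc2ccccc2)c(OCc2ccccc2)c1)[S+](C)(C)=O | intermediate
14 | (2R,3S)-trans-2-[3,4-bis(benzyloxy)benzoyl]-6,7-bis(benzyloxy)-3-(penta-O-benzylcatechin-8-yl)-2,3-dihydrobenzofuran | O=C(c1ccc(OCc2ccccc2)c(OCc2ccccc2)c1)[C@@H]5Oc6c(OCc7ccccc7)c(OCc7ccccc7)ccc6[C@H]5c1c(OCc2ccccc2)cc(OCc2ccccc2)c2C[C@H](OCc3ccccc3)[C@@H](c3ccc(OCc4ccccc4)c(OCc4ccccc4)c3)Oc12 | intermediate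
15 | (S)-[3,4-bis(benzyloxy)phenyl][(2R,3S)-6,7-bis(benzyloxy)-3-(penta-O-benzylcatechin-8-yl)-2,3-dihydrobenzofuran-2-yl]methanol | O[C@@H](c1ccc(OCc2ccccc2)c(OCc2ccccc2)c1)[C@@H]5Oc6c(OCc7ccccc7)c(OCc7ccccc7)ccc6[C@H]5c1c(OCc2ccccc2)cc(OCc2ccccc2)c2C[C@H](OCc3ccccc3)[C@@H](c3ccc(OCc4ccccc4)c(OCc4ccccc4)c3)Oc12 | intermediate
16 | trifluoroacetate of 15 (not isolated) | FC(F)(F)C(=O)O[C@@H](c1ccc(OCc2ccccc2)c(OCc2ccccc2)c1)[C@@H]5Oc6c(OCc7ccccc7)c(OCc7ccccc7)ccc6[C@H]5c1c(OCc2ccccc2)cc(OCc2ccccc2)c2C[C@H](OCc3ccccc3)[C@@H](c3ccc(OCc4ccccc4)c(OCc4ccccc4)c3)Oc12 | intermediate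
17 | bridged aryloxonium ion (O1 bonded to C2, C3 and C8a) as its trifluoroacetate ion pair (not isolated) | c2ccccc2COc1ccc(cc1OCc1ccccc1)[C@H]8[O+]9c6c(OCc7ccccc7)c(OCc7ccccc7)ccc6[C@@H](c1c(OCc2ccccc2)cc(OCc2ccccc2)c2C[C@H](OCc3ccccc3)[C@@H](c3ccc(OCc4ccccc4)c(OCc4ccccc4)c3)Oc12)[C@H]89.[O-]C(=O)C(F)(F)F | intermediate
18 | 3-O-trifluoroacetyl derivative of 19 (not isolated) | c2ccccc2COc1ccc(cc1OCc1ccccc1)[C@H]8Oc6c(OCc7ccccc7)c(OCc7ccccc7)ccc6[C@@H](c1c(OCc2ccccc2)cc(OCc2ccccc2)c2C[C@H](OCc3ccccc3)[C@@H](c3ccc(OCc4ccccc4)c(OCc4ccccc4)c3)Oc12)[C@@H]8OC(=O)C(F)(F)F | intermediate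
19 | 7,8,3',4'-tetra-O-benzylmesquitol-(4α→8)-3,5,7,3',4'-penta-O-benzylcatechin, upper unit (2R,3S,4S) | c2ccccc2COc1ccc(cc1OCc1ccccc1)[C@H]8Oc6c(OCc7ccccc7)c(OCc7ccccc7)ccc6[C@@H](c1c(OCc2ccccc2)cc(OCc2ccccc2)c2C[C@H](OCc3ccccc3)[C@@H](c3ccc(OCc4ccccc4)c(OCc4ccccc4)c3)Oc12)[C@@H]8O | intermediate
20 | mesquitol-(4α→8)-catechin, (2R,3S,4S)-2-(3,4-dihydroxyphenyl)-4-[(2R,3S)-2-(3,4-dihydroxyphenyl)-3,5,7-trihydroxychroman-8-yl]chromane-3,7,8-triol | Oc1ccc([C@H]2Oc3c(ccc(O)c3O)[C@@H](c3c(O)cc(O)c4c3O[C@H](c3ccc(O)c(O)c3)[C@@H](O)C4)[C@@H]2O)cc1O | target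

**Count**

Total: 10 steps. Longest linear sequence: 8 steps (1, 2, 3, 5, 7, 8, 9, 10).

**Steps most likely to fail**

1. Step 9 (the step that bears the label). What may go wrong: the acyloxy group returns to the benzylic carbon without migration of O1, the cation loses H-3 and aromatises to a 2-benzylbenzofuran, or the cation is captured by a neighbouring benzyloxy oxygen or by C6 of a second molecule, so that the ring never enlarges. The fallback uses known chemistry and closes ring C directly at six atoms; it sets out from 9 and comes back at 19. Conjugate addition of (E)-2-[3,4-bis(benzyloxy)phenyl]vinylboronic acid to the quinone methide generated from 9 (3,3'-dibromo-BINOL catalyst, whichever enantiomer favours the 4S adduct, PhCF3, 4 Å MS, rt) should give 2,3-bis(benzyloxy)-6-[(1S,2E)-3-[3,4-bis(benzyloxy)phenyl]-1-(penta-O-benzylcatechin-8-yl)prop-2-en-1-yl]phenol F1, the minor diastereomer being removed by chromatography. Shi epoxidation with the L-sorbose-derived enantiomer of the ketone catalyst and KHSO5 (as 2KHSO5·KHSO4·K2SO4) buffered near pH 8 should give 2,3-bis(benzyloxy)-6-{(S)-[(2S,3S)-3-[3,4-bis(benzyloxy)phenyl]oxiran-2-yl](penta-O-benzylcatechin-8-yl)methyl}phenol F2. Camphorsulfonic acid (cat.) in CH2Cl2 at −20 °C should then let the phenol open the epoxide 6-endo at the benzylic carbon with inversion, which gives 19 with the same 2,3-trans-3,4-trans arrangement.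

2. Step 7. What may go wrong: poor facial selectivity at the methide carbon (the catechin stereocentres are remote and the di-ortho-substituted aryl group twists out of the quinone methide plane), slow conjugate addition to the hindered methide, or sequestration of the acid by the basic ylide. The fallback forms the O–C bond first and the C–C bond second; it sets out from 9 and comes back at 14. O-Alkylation of the phenol of 9 with 2-bromo-1-[3,4-bis(benzyloxy)phenyl]ethanone (K2CO3, acetone, rt) should give 1-[3,4-bis(benzyloxy)phenyl]-2-{2,3-bis(benzyloxy)-6-[hydroxy(penta-O-benzylcatechin-8-yl)methyl]phenoxy}ethanone F3. Sc(OTf)3 (5 mol %) in MeNO2 at 0 °C should ionise the diarylmethanol so that the ketone enol closes the furan ring (intramolecular enol alkylation), and Et3N equilibration gives the trans isomers. The two trans products differ at C3, are diastereomers, and are separated by chromatography to give 14.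

3. Step 8. What may go wrong: loss of facial control in hydride delivery because the aryl ether oxygen chelates zinc only weakly, so that Felkin–Anh delivery competes and gives the syn carbinol, which would lead on to the 2,3-cis flavan. The fallback builds the carbinol by aryl addition to an aldehyde, where the Felkin–Anh sense gives the wanted isomer; it sets out from 9 and comes back at 15. The annulation of step 7 run with dimethylsulfoxonium 2-[methoxy(methyl)amino]-2-oxoethylide should give (2R,3S)-trans-6,7-bis(benzyloxy)-N-methoxy-N-methyl-3-(penta-O-benzylcatechin-8-yl)-2,3-dihydrobenzofuran-2-carboxamide F4. Reduction with i-Bu2AlH (THF, −78 °C) should give (2R,3S)-trans-6,7-bis(benzyloxy)-3-(penta-O-benzylcatechin-8-yl)-2,3-dihydrobenzofuran-2-carbaldehyde F5. 3,4-Bis(benzyloxy)phenylmagnesium bromide (THF, −78 °C) should then add anti to the C2–O1 bond (Felkin–Anh), which for the aldehyde delivers the same (S)-carbinol 15 that chelation gives from the ketone.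

**Further compounds**

F1 | step 9 | 2,3-bis(benzyloxy)-6-[(1S,2E)-3-[3,4-bis(benzyloxy)phenyl]-1-(penta-O-benzylcatechin-8-yl)prop-2-en-1-yl]phenol | Oc5c(OCc6ccccc6)c(OCc6ccccc6)ccc5[C@@H](c1c(OCc2ccccc2)cc(OCc2ccccc2)c2C[C@H](OCc3ccccc3)[C@@H](c3ccc(OCc4ccccc4)c(OCc4ccccc4)c3)Oc12)/C=C/c1ccc(OCc2ccccc2)c(OCc2ccccc2)c1
F2 | step 9 | 2,3-bis(benzyloxy)-6-{(S)-[(2S,3S)-3-[3,4-bis(benzyloxy)phenyl]oxiran-2-yl](penta-O-benzylcatechin-8-yl)methyl}phenol | Oc5c(OCc6ccccc6)c(OCc6ccccc6)ccc5[C@@H](c1c(OCc2ccccc2)cc(OCc2ccccc2)c2C[C@H](OCc3ccccc3)[C@@H](c3ccc(OCc4ccccc4)c(OCc4ccccc4)c3)Oc12)[C@@H]7O[C@H]7c1ccc(OCc2ccccc2)c(OCc2ccccc2)c1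
F3 | step 7 | 1-[3,4-bis(benzyloxy)phenyl]-2-{2,3-bis(benzyloxy)-6-[hydroxy(penta-O-benzylcatechin-8-yl)methyl]phenoxy}ethanone | O=C(COc5c(OCc6ccccc6)c(OCc6ccccc6)ccc5C(O)c1c(OCc2ccccc2)cc(OCc2ccccc2)c2C[C@H](OCc3ccccc3)[C@@H](c3ccc(OCc4ccccc4)c(OCc4ccccc4)c3)Oc12)c1ccc(OCc2ccccc2)c(OCc2ccccc2)c1
F4 | step 8 | (2R,3S)-trans-6,7-bis(benzyloxy)-N-methoxy-N-methyl-3-(penta-O-benzylcatechin-8-yl)-2,3-dihydrobenzofuran-2-carboxamide | CON(C)C(=O)[C@@H]5Oc6c(OCc7ccccc7)c(OCc7ccccc7)ccc6[C@H]5c1c(OCc2ccccc2)cc(OCc2ccccc2)c2C[C@H](OCc3ccccc3)[C@@H](c3ccc(OCc4ccccc4)c(OCc4ccccc4)c3)Oc12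
F5 | step 8 | (2R,3S)-trans-6,7-bis(benzyloxy)-3-(penta-O-benzylcatechin-8-yl)-2,3-dihydrobenzofuran-2-carbaldehyde | O=C[C@@H]5Oc6c(OCc7ccccc7)c(OCc7ccccc7)ccc6[C@H]5c1c(OCc2ccccc2)cc(OCc2ccccc2)c2C[C@H](OCc3ccccc3)[C@@H](c3ccc(OCc4ccccc4)c(OCc4ccccc4)c3)Oc12
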